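**Strategy.** Ring A is disconnected to an acyclic 1,8-enyne (azulene numbering of the core). C2, the methyl- and epoxide-bearing carbon of ring A, sits 1,3 to both fusion carbons C3a and C8a, which is the place the inserted CO takes in a Pauson–Khand cyclopentenone. The ring B atoms C4–C8 between the fusion carbons carry the carbinol (C5), acyloxy (C7) and isopropyl (C8) centres and act as the tether. One cobalt-mediated (2+2+1) cyclocarbonylation forms C3a–C8a and both bonds to the C2 carbonyl, closing rings A and B and setting C8a. The precursor is a (3S,4S,6R)-non-1-en-8-yne with two separate silyl ethers, made from (R)-mevalonolactone and a (Z)-γ-isopropylallylborane.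

Key step: step 8

Remark: the azulene numbering of the bicyclic core (C1–C3, C3a, C4–C8, C8a) is used for all compounds; because O5 and O7 lie on opposite faces of ring B in the target, they are protected as two independent silyl ethers, since one bridging acetal could not span them once ring B is closed.

Step 1
Reactants: 1 (R)-mevalonolactone
Product: 2 (3R)-3,5-dihydroxy-N-methoxy-N,3-dimethylpentanamide
Conditions: MeNH(OMe)·HCl, AlMe3, CH2Cl2, 0 °C to rt; aq. KNaC4H4O6; used directly
Reagents that add atoms: N,O-dimethylhydroxylamine hydrochloride, CNOC.Cl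
Why: Weinreb aminolysis of the δ-lactone by the aluminium amide opens the ring at the acyl carbon only, so the two arms of the future C5 carbinol stay differentiated and its (R) configuration is not touched.

Step 2
Reactants: 2 (3R)-3,5-dihydroxy-N-methoxy-N,3-dimethylpentanamide
Product: 3 (3R)-N-methoxy-N,3-dimethyl-3,5-bis[(triethylsilyl)oxy]pentanamide
Conditions: Et3SiOTf, 2,6-lutidine, CH2Cl2, −78 to 0 °C
Reagents that add atoms: triethylsilyl trifluoromethanesulfonate, CC[Si](CC)(CC)OS(=O)(=O)C(F)(F)F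
Why: Silyl triflate with a hindered pyridine base silylates the tertiary as well as the primary hydroxyl, which stops relactonisation and protects the carbinol for the whole route.

Step 3
Reactants: 3 (3R)-N-methoxy-N,3-dimethyl-3,5-bis[(triethylsilyl)oxy]pentanamide
Product: 4 (3R)-N-methoxy-N,3-dimethyl-5-oxo-3-[(triethylsilyl)oxy]pentanamide
Conditions: (COCl)2, DMSO, CH2Cl2, −78 to −30 °C; then Et3N, −78 °C to rt
Reagents that add atoms: none
Why: Under Swern conditions activated DMSO cleaves a primary triethylsilyl ether and oxidises it directly to the aldehyde (oxidative desilylation), whereas the hindered tertiary silyl ether and the Weinreb amide should be inert.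

Step 4
Reactants: 4 (3R)-N-methoxy-N,3-dimethyl-5-oxo-3-[(triethylsilyl)oxy]pentanamide; 5 dimethyl (1-diazo-2-oxopropyl)phosphonate
Product: 7 (3R)-N-methoxy-N,3-dimethyl-3-[(triethylsilyl)oxy]hex-5-ynamide, via dimethyl (diazomethyl)phosphonate 6 (not isolated)
Conditions: K2CO3, MeOH, 0 °C to rt
Reagents that add atoms: none
Why: Seyferth–Gilbert homologation with the Ohira–Bestmann reagent turns the aldehyde into the terminal alkyne under mild carbonate conditions that the amide and the tertiary silyl ether tolerate.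

Step 5
Reactants: 7 (3R)-N-methoxy-N,3-dimethyl-3-[(triethylsilyl)oxy]hex-5-ynamide
Product: 8 (3R)-3-methyl-3-[(triethylsilyl)oxy]hex-5-ynal
Conditions: i-Bu2AlH, THF, −78 °C; aq. KNaC4H4O6; used crude
Reagents that add atoms: none
Why: Hydride reduction of a Weinreb amide stops at a chelated tetrahedral aluminium adduct that gives the aldehyde only on work-up, and the alkyne is not hydroaluminated at this temperature.

Step 6
Reactants: 8 (3R)-3-methyl-3-[(triethylsilyl)oxy]hex-5-ynal; 9 (Z)-4-methylpent-2-ene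
Product: 13 (3S,4S,6R)-6-methyl-3-(propan-2-yl)-6-[(triethylsilyl)oxy]non-1-en-8-yn-4-ol, via (Z)-(4-methylpent-2-en-1-yl)potassium 10 (not isolated), via (Z)-(4-methylpent-2-en-1-yl)diisopinocampheylborane 11 (not isolated), via diisopinocampheylborinate of the homoallylic alcohol 12 (not isolated)
Conditions: 9, n-BuLi, KOt-Bu, THF, −78 to −50 °C; (+)-Ipc2BOMe [from (−)-α-pinene], −78 °C; BF3·OEt2; 8, −78 °C; then NaOH, H2O2, 0 °C to rt
Reagents that add atoms: none
Why: This is a Brown-type γ-substituted allylboration in which Schlosser metalation of the methyl group keeps the Z geometry, the chair Zimmerman–Traxler transition state turns Z into the syn C7/C8 relationship, and the isopinocampheyl groups from (−)-α-pinene are expected to direct attack to the Re face of the aldehyde (7S,8S), overriding the remote C5 centre.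

Step 7
Reactants: 13 (3S,4S,6R)-6-methyl-3-(propan-2-yl)-6-[(triethylsilyl)oxy]non-1-en-8-yn-4-ol
Product: 14 tert-butyldimethyl{[(3S,4S,6R)-6-methyl-3-(propan-2-yl)-6-[(triethylsilyl)oxy]non-1-en-8-yn-4-yl]oxy}silane
Conditions: t-BuMe2SiOTf, 2,6-lutidine, CH2Cl2, −78 to 0 °C
Reagents that add atoms: tert-butyldimethylsilyl trifluoromethanesulfonate, CC(C)(C)[Si](C)(C)OS(=O)(=O)C(F)(F)F
Why: Silyl triflate silylation of the hindered secondary alcohol gives an ether that withstands cobalt carbonyl, dissolving metal and Grignard reagents and is not tied to O5.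

Step 8
Reactants: 14 tert-butyldimethyl{[(3S,4S,6R)-6-methyl-3-(propan-2-yl)-6-[(triethylsilyl)oxy]non-1-en-8-yn-4-yl]oxy}silane; 15 carbon monoxide (supplied as a ligand of Co2(CO)8)
Product: 17 (5R,7S,8S,8aS)-7-[(tert-butyldimethylsilyl)oxy]-5-methyl-8-(propan-2-yl)-5-[(triethylsilyl)oxy]-4,5,6,7,8,8a-hexahydroazulen-2(1H)-one, via hexacarbonyldicobalt alkyne complex 16 (not isolated)
Conditions: Co2(CO)8 (1.1 equiv), CH2Cl2, rt; then Me3NO·2H2O, 4 Å molecular sieves, CH2Cl2 (high dilution), 0 °C to rt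
Reagents that add atoms: dicobalt octacarbonyl Co2(CO)8, [C-]#[O+].[C-]#[O+].[C-]#[O+].[C-]#[O+].[C-]#[O+].[C-]#[O+].[C-]#[O+].[C-]#[O+].[Co].[Co] (carrier of 15)
Why: Co2(CO)8 (zerovalent cobalt) converts the terminal alkyne into the hexacarbonyldicobalt complex 16; Me3NO then oxidises off a CO ligand, the vinyl group coordinates and inserts into the Co–C bond of the internal alkyne carbon, CO migrates into the cobaltacycle and reductive elimination releases the enone. The closest known reaction is the amine-oxide-promoted intramolecular Pauson–Khand reaction of enynes, used here in its uncommon 1,8-enyne version that gives a bicyclo[5.3.0]decenone. Ring B closes in the seven-membered mode by forming C3a–C8a between the internal alkyne carbon and the internal alkene carbon, and ring A closes as the five-membered enone through the C1–C2 and C2–C3 bonds to the inserted CO. C8a is the only new stereocentre and is controlled by C8: in the chair-like metallacycle the C8–H bond lies in the plane of the vinyl group (minimal 1,3-allylic strain), so the C8 isopropyl, the C7 silyloxy group and the new C8a–C1 bond are all pseudo-equatorial and H-8a ends up anti to H-8. The step needs seven-membered closure ahead of intermolecular reaction of the alkyne complex, and one alkene face; the quaternary C5 with its bulky triethylsilyloxy group (gem-disubstituent effect), the vicinal branches at C7 and C8, the unhindered terminal alkyne and high dilution are what should secure them.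

Step 9
Reactants: 17 (5R,7S,8S,8aS)-7-[(tert-butyldimethylsilyl)oxy]-5-methyl-8-(propan-2-yl)-5-[(triethylsilyl)oxy]-4,5,6,7,8,8a-hexahydroazulen-2(1H)-one
Product: 19 (3aS,5R,7S,8S,8aR)-7-[(tert-butyldimethylsilyl)oxy]-5-methyl-8-(propan-2-yl)-5-[(triethylsilyl)oxy]-1,3a,4,5,6,7,8,8a-octahydroazulen-2-yl trifluoromethanesulfonate, via lithium enolate 18 (not isolated)
Conditions: Li, NH3(l), THF, t-BuOH (1 equiv), −78 °C; isoprene; NH3 removed; PhNTf2 (excess), THF, −78 to 0 °C
Reagents that add atoms: N-phenylbis(trifluoromethanesulfonimide), O=S(=O)(N(c1ccccc1)S(=O)(=O)C(F)(F)F)C(F)(F)F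
Why: Dissolving-metal (Birch-type) reduction of the enone gives a β-carbanion whose protonation at C3a is expected to give the more stable trans ring fusion (H-3a anti to H-8a), and the regiodefined C2–C3 lithium enolate left behind is trapped on oxygen as the enol triflate, which fixes the position of the future alkene.

Step 10
Reactants: 19 (3aS,5R,7S,8S,8aR)-7-[(tert-butyldimethylsilyl)oxy]-5-methyl-8-(propan-2-yl)-5-[(triethylsilyl)oxy]-1,3a,4,5,6,7,8,8a-octahydroazulen-2-yl trifluoromethanesulfonate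
Product: 20 tert-butyl{[(3aS,5R,7S,8S,8aR)-2,5-dimethyl-8-(propan-2-yl)-5-[(triethylsilyl)oxy]-1,3a,4,5,6,7,8,8a-octahydroazulen-7-yl]oxy}dimethylsilane
Conditions: MeMgBr, Fe(acac)3 (cat.), THF/NMP, −30 to 0 °C
Reagents that add atoms: methylmagnesium bromide, C[Mg]Br
Why: Iron-catalysed Kumada-type cross-coupling of an alkenyl triflate with a methyl Grignard reagent replaces the triflate by methyl without moving the double bond and leaves silyl ethers untouched.

Step 11
Reactants: 20 tert-butyl{[(3aS,5R,7S,8S,8aR)-2,5-dimethyl-8-(propan-2-yl)-5-[(triethylsilyl)oxy]-1,3a,4,5,6,7,8,8a-octahydroazulen-7-yl]oxy}dimethylsilane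
Product: 21 (3aS,5R,7S,8S,8aR)-2,5-dimethyl-8-(propan-2-yl)-1,3a,4,5,6,7,8,8a-octahydroazulene-5,7-diol
Conditions: Bu4NF, THF, 50 °C
Reagents that add atoms: none
Why: Fluoride cleaves both silyl ethers, and the substrate carries nothing else that is sensitive to fluoride or mild base.

Step 12
Reactants: 21 (3aS,5R,7S,8S,8aR)-2,5-dimethyl-8-(propan-2-yl)-1,3a,4,5,6,7,8,8a-octahydroazulene-5,7-diol; 22 4-(acetyloxy)benzoyl chloride
Product: 23 (3aS,5R,7S,8S,8aR)-5-hydroxy-2,5-dimethyl-8-(propan-2-yl)-1,3a,4,5,6,7,8,8a-octahydroazulen-7-yl 4-(acetyloxy)benzoate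
Conditions: Et3N, DMAP (cat.), CH2Cl2, 0 °C to rt
Reagents that add atoms: none
Why: DMAP-catalysed acylation by the acid chloride should take place at the secondary C7 hydroxyl only, because the tertiary C5 hydroxyl is too hindered to be acylated under these conditions.

Step 13
Reactants: 23 (3aS,5R,7S,8S,8aR)-5-hydroxy-2,5-dimethyl-8-(propan-2-yl)-1,3a,4,5,6,7,8,8a-octahydroazulen-7-yl 4-(acetyloxy)benzoate
Product: 24 (2R,3S,3aS,5R,7S,8S,8aR)-2,3-epoxy-5-hydroxy-2,5-dimethyl-8-(propan-2-yl)decahydroazulen-7-yl 4-(acetyloxy)benzoate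
Conditions: VO(acac)2 (cat.), t-BuOOH, CH2Cl2, 0 °C to rt
Reagents that add atoms: tert-butyl hydroperoxide, CC(C)(C)OO
Why: In this vanadium-catalysed hydroxyl-directed epoxidation the β-oriented tertiary C5 hydroxyl, bishomoallylic to C2=C3, binds the metal and should deliver the peroxide oxygen to the β face, setting C2 (R) and C3 (S); the resulting cis epoxy alcohol cannot close to a cyclic ether because backside attack is geometrically impossible.

Step 14
Reactants: 24 (2R,3S,3aS,5R,7S,8S,8aR)-2,3-epoxy-5-hydroxy-2,5-dimethyl-8-(propan-2-yl)decahydroazulen-7-yl 4-(acetyloxy)benzoate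
Product: 25 CNP0245441.1, (2R,3S,3aS,5R,7S,8S,8aR)-2,3-epoxy-5-hydroxy-2,5-dimethyl-8-(propan-2-yl)decahydroazulen-7-yl 4-hydroxybenzoate
Conditions: K2CO3 (cat.), MeOH, 0 °C
Reagents that add atoms: none
Why: Transesterification removes the phenolic acetate, which is far more electrophilic than the hindered secondary benzoate, and the benzoate is deactivated further once the phenoxide forms, so ester and epoxide should survive.

**Compound list**

1 | (R)-mevalonolactone, (4R)-4-hydroxy-4-methyloxan-2-one | C[C@@]1(O)CCOC(=O)C1 | starting material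
2 | (3R)-3,5-dihydroxy-N-methoxy-N,3-dimethylpentanamide | C[C@@](O)(CCO)CC(=O)N(C)OC | intermediate
3 | (3R)-N-methoxy-N,3-dimethyl-3,5-bis[(triethylsilyl)oxy]pentanamide | C[C@@](O[Si](CC)(CC)CC)(CCO[Si](CC)(CC)CC)CC(=O)N(C)OC | intermediate
4 | (3R)-N-methoxy-N,3-dimethyl-5-oxo-3-[(triethylsilyl)oxy]pentanamide | C[C@@](O[Si](CC)(CC)CC)(CC=O)CC(=O)N(C)OC | intermediate
5 | dimethyl (1-diazo-2-oxopropyl)phosphonate | CC(=O)C(=[N+]=[N-])P(=O)(OC)OC | starting material
6 | dimethyl (diazomethyl)phosphonate | COP(=O)(OC)C=[N+]=[N-] | intermediate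
7 | (3R)-N-methoxy-N,3-dimethyl-3-[(triethylsilyl)oxy]hex-5-ynamide | C[C@@](O[Si](CC)(CC)CC)(CC#C)CC(=O)N(C)OC | intermediate
8 | (3R)-3-methyl-3-[(triethylsilyl)oxy]hex-5-ynal | C[C@@](O[Si](CC)(CC)CC)(CC#C)CC=O | intermediate
9 | (Z)-4-methylpent-2-ene | C/C=C\C(C)C | starting material
10 | (Z)-(4-methylpent-2-en-1-yl)potassium | CC(C)/C=C\C[K] | intermediate
11 | (Z)-(4-methylpent-2-en-1-yl)bis[(1S,2R,3S,5S)-2,6,6-trimethylbicyclo[3.1.1]heptan-3-yl]borane | CC(C)/C=C\CB([C@H]1C[C@H]2C[C@@H]([C@@H]1C)C2(C)C)[C@H]1C[C@H]2C[C@@H]([C@@H]1C)C2(C)C | intermediate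
12 | diisopinocampheylborinic ester of 13 (O-B(Ipc)2 at C4 of the nonenyne) | CC(C)[C@@H](C=C)[C@@H](OB([C@H]1C[C@H]2C[C@@H]([C@@H]1C)C2(C)C)[C@H]1C[C@H]2C[C@@H]([C@@H]1C)C2(C)C)C[C@@](C)(CC#C)O[Si](CC)(CC)CC | intermediate
13 | (3S,4S,6R)-6-methyl-3-(propan-2-yl)-6-[(triethylsilyl)oxy]non-1-en-8-yn-4-ol | CC(C)[C@@H](C=C)[C@@H](O)C[C@@](C)(CC#C)O[Si](CC)(CC)CC | intermediate
14 | tert-butyldimethyl{[(3S,4S,6R)-6-methyl-3-(propan-2-yl)-6-[(triethylsilyl)oxy]non-1-en-8-yn-4-yl]oxy}silane | CC(C)[C@@H](C=C)[C@@H](O[Si](C)(C)C(C)(C)C)C[C@@](C)(CC#C)O[Si](CC)(CC)CC | intermediate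
15 | carbon monoxide | [C-]#[O+] | starting material
16 | hexacarbonyldicobalt complex of the alkyne of 14 (C2Co2 tetrahedrane) | CC(C)[C@@H](C=C)[C@@H](O[Si](C)(C)C(C)(C)C)C[C@@](C)(CC12[CH]3[Co]1(=C=O)(=C=O)(=C=O)[Co]23(=C=O)(=C=O)=C=O)O[Si](CC)(CC)CC | intermediate
17 | (5R,7S,8S,8aS)-7-[(tert-butyldimethylsilyl)oxy]-5-methyl-8-(propan-2-yl)-5-[(triethylsilyl)oxy]-4,5,6,7,8,8a-hexahydroazulen-2(1H)-one | CC(C)[C@H]1[C@@H]2CC(=O)C=C2C[C@@](C)(O[Si](CC)(CC)CC)C[C@@H]1O[Si](C)(C)C(C)(C)C | intermediate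
18 | lithium (3aS,5R,7S,8S,8aR)-7-[(tert-butyldimethylsilyl)oxy]-5-methyl-8-(propan-2-yl)-5-[(triethylsilyl)oxy]-1,3a,4,5,6,7,8,8a-octahydroazulen-2-olate | CC(C)[C@H]1[C@@H]2CC(O[Li])=C[C@H]2C[C@@](C)(O[Si](CC)(CC)CC)C[C@@H]1O[Si](C)(C)C(C)(C)C | intermediate
19 | (3aS,5R,7S,8S,8aR)-7-[(tert-butyldimethylsilyl)oxy]-5-methyl-8-(propan-2-yl)-5-[(triethylsilyl)oxy]-1,3a,4,5,6,7,8,8a-octahydroazulen-2-yl trifluoromethanesulfonate | CC(C)[C@H]1[C@@H]2CC(OS(=O)(=O)C(F)(F)F)=C[C@H]2C[C@@](C)(O[Si](CC)(CC)CC)C[C@@H]1O[Si](C)(C)C(C)(C)C | intermediate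
20 | tert-butyl{[(3aS,5R,7S,8S,8aR)-2,5-dimethyl-8-(propan-2-yl)-5-[(triethylsilyl)oxy]-1,3a,4,5,6,7,8,8a-octahydroazulen-7-yl]oxy}dimethylsilane | CC(C)[C@H]1[C@@H]2CC(C)=C[C@H]2C[C@@](C)(O[Si](CC)(CC)CC)C[C@@H]1O[Si](C)(C)C(C)(C)C | intermediate
21 | (3aS,5R,7S,8S,8aR)-2,5-dimethyl-8-(propan-2-yl)-1,3a,4,5,6,7,8,8a-octahydroazulene-5,7-diol | CC(C)[C@H]1[C@@H]2CC(C)=C[C@H]2C[C@@](C)(O)C[C@@H]1O | intermediate
22 | 4-(acetyloxy)benzoyl chloride | CC(=O)Oc1ccc(cc1)C(Cl)=O | starting material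
23 | (3aS,5R,7S,8S,8aR)-5-hydroxy-2,5-dimethyl-8-(propan-2-yl)-1,3a,4,5,6,7,8,8a-octahydroazulen-7-yl 4-(acetyloxy)benzoate | CC(C)[C@H]1[C@@H]2CC(C)=C[C@H]2C[C@@](C)(O)C[C@@H]1OC(=O)c1ccc(OC(C)=O)cc1 | intermediate
24 | (2R,3S,3aS,5R,7S,8S,8aR)-2,3-epoxy-5-hydroxy-2,5-dimethyl-8-(propan-2-yl)decahydroazulen-7-yl 4-(acetyloxy)benzoate | CC(C)[C@H]1[C@@H]2C[C@@]3(C)O[C@H]3[C@H]2C[C@@](C)(O)C[C@@H]1OC(=O)c1ccc(OC(C)=O)cc1 | intermediate
25 | CNP0245441.1, (2R,3S,3aS,5R,7S,8S,8aR)-2,3-epoxy-5-hydroxy-2,5-dimethyl-8-(propan-2-yl)decahydroazulen-7-yl 4-hydroxybenzoate | CC(C)[C@H]1[C@@H]2C[C@@]3(C)O[C@H]3[C@H]2C[C@@](C)(O)C[C@@H]1OC(=O)c1ccc(O)cc1 | target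

**Step count.** Total: 14 steps. Longest linear sequence: 14 steps (1 to 25).

**Steps most likely to fail**

Step 8. Closure of the seven-membered ring may be too slow, so that the alkyne–cobalt complex decomposes or reacts intermolecularly before the vinyl group inserts. The fallback builds ring B by olefin metathesis and ring A by aldol condensation, setting out from 14 and coming back at 17.
- Gold-catalysed Markovnikov hydration of the alkyne ((IPr)AuCl with AgSbF6, aqueous dioxane; IPr = 1,3-bis(2,6-diisopropylphenyl)imidazol-2-ylidene) would give the methyl ketone F1.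
- Kinetic enolisation at the methyl group (LiN(i-Pr)2, Me3SiCl, THF, −78 °C) would give the 2-silyloxy-1,8-diene F2.
- Ring-closing metathesis with the second-generation Grubbs catalyst (H2IMes)(PCy3)Cl2Ru=CHPh would give the seven-membered cyclic silyl enol ether F3.
- Regiospecific Tsuji–Trost allylation of the silyl enol ether (allyl methyl carbonate, Pd2(dba)3 (zerovalent palladium), dppe, THF) would give the 2-allylcycloheptanone F4; its epimerisable C8a should settle anti to the isopropyl group.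
- Wacker oxidation (PdCl2 (divalent palladium), CuCl, O2, DMF/H2O) would give the 1,4-diketone F5.
- Intramolecular aldol condensation (KOH, MeOH), in which the methyl ketone enolate attacks the ring ketone, would give 17.

Step 13. Coordination of vanadium by a tertiary, bishomoallylic hydroxyl may be too weak, so that oxygen is delivered slowly or mainly to the α face. The fallback reaches the β epoxide through a bromohydrin, which inverts the facial outcome of an electrophile that prefers the α face; it sets out from 20 and comes back at 24.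
- N-Bromosuccinimide in THF/H2O would form the α bromonium ion, which water opens at C2 from the β face to give the bromohydrin F6.
- K2CO3 in MeOH would close the β epoxide F7 by displacement of bromide with inversion at C3.
- Bu4NF in THF would give the epoxy diol F8.
- Acylation of the C7 hydroxyl with 22 (Et3N, DMAP, CH2Cl2) would give 24.

Step 6. Metalation of 9 at the wrong allylic position, or loss of Z geometry in the allylpotassium, would erode regio- and diastereoselectivity. The fallback sets the same two centres by an Evans syn-aldol reaction, setting out from 8 and coming back at 14.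
- Addition of the dibutylboron enolate of (R)-4-benzyl-3-(3-methylbutanoyl)-1,3-oxazolidin-2-one (Bu2BOTf, i-Pr2NEt, CH2Cl2, −78 to 0 °C) to 8 would give the syn aldol adduct F9.
- Silylation (t-BuMe2SiOTf, 2,6-lutidine) would give the silyl ether F10.
- Reductive removal of the auxiliary (LiBH4, MeOH, THF) would give the primary alcohol F11.
- Dess–Martin oxidation would give the aldehyde F12.
- Wittig methylenation (Ph3P=CH2, THF, −78 to 0 °C) would give 14.

**Further compounds**

F1 | step 8 | methyl ketone from hydration of the alkyne of 14, 6-[(tert-butyldimethylsilyl)oxy]-4-methyl-7-(propan-2-yl)-4-[(triethylsilyl)oxy]non-8-en-2-one (stereocentres as in 14) | CC(C)[C@@H](C=C)[C@@H](O[Si](C)(C)C(C)(C)C)C[C@@](C)(CC(C)=O)O[Si](CC)(CC)CC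
F2 | step 8 | 2-(trimethylsilyloxy)-1,8-diene, terminal trimethylsilyl enol ether of F1 | CC(C)[C@@H](C=C)[C@@H](O[Si](C)(C)C(C)(C)C)C[C@@](C)(CC(=C)O[Si](C)(C)C)O[Si](CC)(CC)CC
F3 | step 8 | cyclohept-1-enyl trimethylsilyl ether (C3a=C8a) carrying the C5, C7 and C8 substituents | CC(C)[C@H]1C=C(O[Si](C)(C)C)C[C@@](C)(O[Si](CC)(CC)CC)C[C@@H]1O[Si](C)(C)C(C)(C)C
F4 | step 8 | 2-allylcycloheptanone (ketone at C3a, allyl at C8a anti to isopropyl) | CC(C)[C@H]1[C@H](CC=C)C(=O)C[C@@](C)(O[Si](CC)(CC)CC)C[C@@H]1O[Si](C)(C)C(C)(C)C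
F5 | step 8 | 2-(2-oxopropyl)cycloheptanone, the 1,4-diketone | CC(C)[C@H]1[C@H](CC(C)=O)C(=O)C[C@@](C)(O[Si](CC)(CC)CC)C[C@@H]1O[Si](C)(C)C(C)(C)C
F6 | step 13 | bromohydrin of 20 (C2 β-hydroxyl, C3 α-bromide) | CC(C)[C@H]1[C@@H]2C[C@@](C)(O)[C@H](Br)[C@H]2C[C@@](C)(O[Si](CC)(CC)CC)C[C@@H]1O[Si](C)(C)C(C)(C)C
F7 | step 13 | β-2,3-epoxide of 20, both silyl ethers in place | CC(C)[C@H]1[C@@H]2C[C@@]3(C)O[C@H]3[C@H]2C[C@@](C)(O[Si](CC)(CC)CC)C[C@@H]1O[Si](C)(C)C(C)(C)C
F8 | step 13 | (2R,3S,3aS,5R,7S,8S,8aR)-2,3-epoxy-2,5-dimethyl-8-(propan-2-yl)decahydroazulene-5,7-diol | CC(C)[C@H]1[C@@H]2C[C@@]3(C)O[C@H]3[C@H]2C[C@@](C)(O)C[C@@H]1O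
F9 | step 6 | (R)-4-benzyl-3-[(2R,3S,5R)-3-hydroxy-5-methyl-2-(propan-2-yl)-5-[(triethylsilyl)oxy]oct-7-ynoyl]-1,3-oxazolidin-2-one | CC(C)[C@@H](C(=O)N1[C@H](Cc2ccccc2)COC1=O)[C@@H](O)C[C@@](C)(CC#C)O[Si](CC)(CC)CC
F10 | step 6 | tert-butyldimethylsilyl ether of F9 | CC(C)[C@@H](C(=O)N1[C@H](Cc2ccccc2)COC1=O)[C@@H](O[Si](C)(C)C(C)(C)C)C[C@@](C)(CC#C)O[Si](CC)(CC)CC
F11 | step 6 | (2S,3S,5R)-3-[(tert-butyldimethylsilyl)oxy]-5-methyl-2-(propan-2-yl)-5-[(triethylsilyl)oxy]oct-7-yn-1-ol | CC(C)[C@@H](CO)[C@@H](O[Si](C)(C)C(C)(C)C)C[C@@](C)(CC#C)O[Si](CC)(CC)CC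
F12 | step 6 | (2R,3S,5R)-3-[(tert-butyldimethylsilyl)oxy]-5-methyl-2-(propan-2-yl)-5-[(triethylsilyl)oxy]oct-7-ynal | CC(C)[C@@H](C=O)[C@@H](O[Si](C)(C)C(C)(C)C)C[C@@](C)(CC#C)O[Si](CC)(CC)CC
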